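(The numbers in the tables were computed on assumed constants, noise included.)

If enzyme dies while it works, stop asking how much was charged and ask how much still works at the moment you look.

| flask | substrate | enzyme | remark |
|---|---|---|---|
| Thursday's | 0.070 M | 8.5 µM | run made earlier |
| Friday's | 0.11 M | 8.5 µM | run made earlier |
| Saturday's | 0.050 M | 17 µM | run made earlier |
| flask | 0.050 M | 8.5 µM |  |

| Thursday's: time / d | Thursday's: product / % | Friday's: time / d | Friday's: product / % | Saturday's: time / d | Saturday's: product / % |
|---|---|---|---|---|---|
| 0.333 | 17 | 0.500 | 23 | 0.333 | 36 |
| 0.833 | 39 | 1.25 | 39 | 0.833 | 62 |
| 1.67 | 59 | 2.50 | 56 | 1.67 | 81 |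
| 4.00 | 81 | 4.00 | 65 | 4.00 | 95 |

(each reading ± 2 percentage points)

- apparent order in enzyme when 30% of the substrate are converted (percent change of the rate of making product for one percent more enzyme charged)



Start with order one, since at fixed composition the rate follows the working enzyme. Then object, and work with the fraction left. In Saturday's run, which has the flask's substrate charge, the logarithm of the fraction left falls at 1.34 /d at first, but at 0.573 /d between 1.67 d and 4.00 d. Read that fall as enzyme dying, at 0.318 /d.

Now suppose rate and loss are both proportional to working enzyme. At one substrate charge, the amount lost by a given conversion is then the same for any enzyme charge, so extra enzyme charged is extra enzyme working, and the order equals enzyme charged over enzyme working. Scale Saturday's first constant to the flask's enzyme, and 30% takes 0.532 d. The flask then keeps 84.4%: this is the working share, enzyme still active over enzyme charged. My order is its inverse, 1.18.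

Object again: Thursday's run, reckoned the same way, gives only 0.198 /d, but its substrate charge differs, so keep Saturday's. Friday's run still has 35.0% left at 4.00 d, against 19.0% in Thursday's, and slowing by product leaves the order at one. That doubt stays open.

The forecast, lower than mine, says 1.05, judging “The data can't fully separate these”.

The flask gives 1.2, at 0.550 d.

    substrate + enzyme → product + enzyme, rate k1*[substrate]^1.5*[enzyme]/(1 + ([substrate]/Kh1)^1.5) (0.0707 M, k = 25200 /M^1.5/h)
    substrate + enzyme → spent catalyst (k = 0.366 /M/h)

Already at 0.400 d the flask holds 85.8% of its charge as enzyme and 14.2% as spent catalyst. Read through the working share, the flask's order means 81.7% still working at 0.550 d, against my 84.4%. Carry that share to Saturday's run, with the same substrate charge and twice the enzyme. The 1.55 µM lost in the flask by 30% is the same amount there, so the share in Saturday's run is 90.9% and the order 1.10.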